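The easy step was to turn each run's last target reading into a concentration, so that runs with different charges could be compared in absolute amounts.

| setting | Thursday's | Sunday's | gamma | epsilon |
|---|---|---|---|---|
| substrate | 0.25 M | 0.40 M | 0.18 M | 0.18 M |
| gas phase | 40 mM (held) | 40 mM (held) | 40 mM (held) | 40 mM (held) |
| remark | run made earlier | run made earlier |  |  |
| time |  |  | 2.5 h | 5.0 h |

| run | time / min | target / % | substrate / % |
|---|---|---|---|
| Thursday's | 10.0 | 2.6 | 98.3 |
| Thursday's | 20.0 | 6.0 | 94.1 |
| Thursday's | 30.0 | 8.9 | 89.1 |
| Thursday's | 60.0 | 18.3 | 76.6 |
| Thursday's | 120 | 35.0 | 50.2 |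
| Sunday's | 10.0 | 1.7 | 98.2 |
| Sunday's | 20.0 | 3.5 | 95.8 |
| Sunday's | 30.0 | 6.7 | 91.4 |
| Sunday's | 60.0 | 11.6 | 81.9 |
| Sunday's | 120 | 22.4 | 61.7 |

(standard deviation of a reading: 0.5 percentage points)

- at the start none of the gas phase is in solution

1. which one finishes higher in amount of target, in percent of the substrate charged ("neither" within 2 percentage points) (gamma / epsilon / neither)
2. amount of target at the end, in percent of the substrate charged, gamma
3. amount of target at the end, in percent of the substrate charged, epsilon

Thursday's run gave a mean target formation rate of 0.729 mM min⁻¹ over 120 min and Sunday's run gave 0.747 mM min⁻¹, although Sunday's [substrate] was charged 1.60 times as high. My rule of thumb was therefore zero order in substrate: target in percent equals rate times time over charge. With Thursday's rate, gamma came to 60.8%, but epsilon, with the same charge, came to an impossible 122%.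

The border was a ratio. A charged [substrate] of 0.18 M at that rate lasts 4.11 h, and this charge time, charged substrate over target formation rate, is what I carried. Gamma stood at 0.608 charge times, inside the rule. Epsilon stood at 1.22, past it, so in my estimate substrate was the limiting reagent there. Thursday's last readings put target at 70.3% of the substrate consumed, and I took that share as my figure for epsilon.

The forecast chose epsilon, with 58% (52% to 63%) for gamma and 76% (67% to 84%) for epsilon, on the ground that target “forms at the same absolute rate in both runs”. Its epsilon stood higher than mine.

The flask gave 51.8% for gamma and 68.9% for epsilon, so epsilon finished higher, and the forecast stood 6.2 percentage points and 7.1 points too high.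

    gas phase ⇌ dissolved gas, rate k1*(csat - [dissolved gas]) (kL = 2.00 h⁻¹)
    substrate + dissolved gas → target (k = 31.0 M⁻¹ h⁻¹)
    dissolved gas + target → over-reacted product (k = 0.860 M⁻¹ h⁻¹)
    substrate + target → side product (k = 1.10 M⁻¹ h⁻¹)
    dissolved gas ⇌ dormant form (K = 11.0, k = 0.260 h⁻¹)

At the end of gamma the flask held 14.9% of side product beside 32.4% of substrate. The charge time of 4.11 h lay between the two times: at 0.608 charge times gamma had converted 67.6%, and at 1.22 epsilon had converted 96.5%.

For a neighbour flask, like epsilon but charged with 0.072 M, the charge time was 1.65 h, so the run lasted 3.04 charge times and lay past the border. The computed flask ended with 1.39% of its substrate left and 82.3% of target.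

Readings and results stem from a simulated flask from invented constants; scatter was added.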